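**Plan**

1. Numbering and abbreviation: lignan numbering is used (C7/C7' aryl-bearing carbons, C8/C8' ring-fusion carbons, C9/C9' methylenes; the unprimed half carries the acetoxy group; ring A = O–C9–C8–C8'–C7', ring B = C8–C7–O–C9'–C8'). The target as drawn is 7S,8R,7'R,8'S, and Ar = 3-methoxy-4-(triisopropylsilyloxy)phenyl.
2. Retrosynthetic cuts, in order: the two aryl O–Si bonds and the acetyl C–O bond; the C9 methylene back to a lactone carbonyl (activating group for C8); the C7–C8 bond of ring B, with C7 returned to O8, so that ring B becomes a six-membered 2-aryl-1,3-dioxane (O8, C7, O, C9', C8', C8) fused to the γ-lactone form of ring A; then the O8–C7 acetal bond (back to a benzyl ether C–H), the O–C7H2 ether bond, the C8–O8 bond, and the C7'–C8' bond together with the lactone C–O bond.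
3. Forward order: an Evans aldol joins C7'–C8' and ring A closes at once as the lactone; C9' is freed and benzylated with the second aryl unit, C8 is hydroxylated, and DDQ closes the dioxane; step 10 contracts the dioxane to ring B; C9 is then reduced to CH2, O8 is acetylated and the phenols are freed.
4. Stereochemistry: C7' and C8' come from the (R)-4-benzyloxazolidinone syn-aldol; the oxygen on C8 enters anti to the C8' side chain; C7 is set as the equatorial acetal carbon and carried into ring B with retention; the quaternary C8 is fixed by the tether (cis ring fusion).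
5. Enabling feature: C8 bears an oxygen and is α to C9, which can be a carbonyl, and O8 stands 1,3 to the ring-B oxygen across C8'–C9'. The aryl carbon C7 can therefore bridge the two oxygens as an acetal, and a [1,2] shift of C7 from O8 to the C8 enolate carbon turns the six-membered ring into ring B, making the C7–C8 bond, the tertiary C8–O centre and both stereocentres in one event.

Key step: step 10

**Route**

Step 1
Reactants: 1 vanillin
Product: 2 3-methoxy-4-(triisopropylsilyloxy)benzaldehyde
Conditions: i-Pr3SiCl, imidazole, DMF, rt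
Reagents that add atoms: triisopropylsilyl chloride, CC(C)[Si](Cl)(C(C)C)C(C)C
Why: Imidazole-promoted silylation of the phenol gives an aryl silyl ether that should survive amide bases, hydrides, DDQ and BF3·OEt2 and fall to fluoride at the end.

Step 2
Reactants: 2 3-methoxy-4-(triisopropylsilyloxy)benzaldehyde
Product: 3 [3-methoxy-4-(triisopropylsilyloxy)phenyl]methanol
Conditions: NaBH4, MeOH, 0 °C
Reagents that add atoms: none
Why: Borohydride reduction of the aryl aldehyde to the benzylic alcohol, with the aryl silyl ether left untouched.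

Step 3
Reactants: 3 [3-methoxy-4-(triisopropylsilyloxy)phenyl]methanol
Product: 4 3-methoxy-4-(triisopropylsilyloxy)benzyl 2,2,2-trichloroacetimidate
Conditions: Cl3CCN, DBU (cat.), CH2Cl2, 0 °C
Reagents that add atoms: trichloroacetonitrile, ClC(Cl)(Cl)C#N
Why: Base-catalysed addition of the alcohol to the nitrile gives the trichloroacetimidate, the standard acid-activated donor for electron-rich benzyl ethers.

Step 4
Reactants: 5 (R)-4-benzyloxazolidin-2-one; 6 methyl 4-chloro-4-oxobutanoate
Product: 7 methyl 4-[(R)-4-benzyl-2-oxooxazolidin-3-yl]-4-oxobutanoate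
Conditions: n-BuLi, THF, −78 °C; then 6, −78 to 0 °C
Reagents that add atoms: none
Why: N-Acylation of the lithiated oxazolidinone by the acid chloride, which is far more electrophilic than the methyl ester.

Step 5
Reactants: 7 methyl 4-[(R)-4-benzyl-2-oxooxazolidin-3-yl]-4-oxobutanoate; 2 3-methoxy-4-(triisopropylsilyloxy)benzaldehyde
Product: 9 (R)-4-benzyl-3-{[(2R,3R)-2-Ar-5-oxotetrahydrofuran-3-yl]carbonyl}oxazolidin-2-one (trans-lactone imide), via syn-aldol adduct 8 (not isolated)
Conditions: Bu2BOTf, i-Pr2NEt, CH2Cl2, −78 to 0 °C; then 2, −78 to 0 °C; pH 7 buffer, MeOH, H2O2, 0 °C; then p-TsOH·H2O (cat.), CH2Cl2, rt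
Reagents that add atoms: none
Why: Evans syn-aldol reaction in which the Z-boron enolate of the imide (the ester is not enolised) adds to 2 through a chair Zimmerman–Traxler transition state on the face away from the benzyl group, setting C8' and C7' (3R,4R in 8), after which the γ-hydroxy ester should lactonise (5-exo-trig) to the trans-lactone.

Step 6
Reactants: 9 trans-lactone imide
Product: 10 (4S,5R)-5-Ar-4-(hydroxymethyl)dihydrofuran-2(3H)-one
Conditions: NaBH4, THF/H2O, 0 °C to rt
Reagents that add atoms: none
Why: Reductive cleavage of the N-acyl oxazolidinone, whose exocyclic carbonyl is more electrophilic than the lactone, should give the primary alcohol and release the auxiliary without touching a stereocentre.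

Step 7
Reactants: 10 (4S,5R)-5-Ar-4-(hydroxymethyl)dihydrofuran-2(3H)-one; 4 3-methoxy-4-(triisopropylsilyloxy)benzyl 2,2,2-trichloroacetimidate
Product: 11 (4S,5R)-5-Ar-4-(ArCH2OCH2)dihydrofuran-2(3H)-one
Conditions: CSA (cat.), CH2Cl2, 0 °C to rt
Reagents that add atoms: none
Why: Acid-catalysed benzylation with a trichloroacetimidate (SN1-type transfer of the stabilised benzyl cation) works without base, so the lactone should not migrate to the primary oxygen; this ether is the protecting group for O9' and the future C7.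

Step 8
Reactants: 11 (4S,5R)-5-Ar-4-(ArCH2OCH2)dihydrofuran-2(3H)-one
Product: 13 (3R,4R,5R)-5-Ar-3-hydroxy-4-(ArCH2OCH2)dihydrofuran-2(3H)-one (all-trans), via potassium enolate 12 (not isolated)
Conditions: KN(SiMe3)2, THF, −78 °C; then 3-phenyl-2-(phenylsulfonyl)oxaziridine, −78 °C; aq. NH4Cl
Reagents that add atoms: 3-phenyl-2-(phenylsulfonyl)oxaziridine (Davis oxaziridine), O=S(=O)(N1OC1c2ccccc2)c3ccccc3
Why: Enolate hydroxylation with the Davis oxaziridine, in which the oxidant should approach anti to the adjacent C8' side chain and so place the new C8 hydroxyl trans to it (3R).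

Step 9
Reactants: 13 all-trans α-hydroxy lactone
Product: 14 acetal lactone (7R,8R,7'R,8'S): 2-Ar-1,3-dioxane (O8–C7–O–C9'–C8'–C8) trans-fused at C8–C8' to the 5-Ar γ-lactone, with aryl, C9 and C7' all equatorial
Conditions: DDQ, 4 Å molecular sieves, CH2Cl2, 0 °C to rt
Reagents that add atoms: none
Why: Oxidative acetal formation in which DDQ abstracts hydride from the electron-rich benzyl ether and the C8 hydroxyl traps the aryl-stabilised oxocarbenium ion (6-endo-trig); the aryl should take the equatorial position of the chair, trans to C7' across the ring, which sets C7, while the lactone-bound benzylic C7'–H is deactivated by its acyloxy group.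

Step 10
Reactants: 14 acetal lactone
Product: 16 (7S,8S,7'R,8'S)-1-hydroxy-4,8-di-Ar-3,7-dioxabicyclo[3.3.0]octan-2-one (cis-fused 8-hydroxy lactone), via potassium enolate 15 (not isolated)
Conditions: KN(SiMe3)2, THF, −78 °C, then warm to 0 °C; aq. NH4Cl
Reagents that add atoms: none
Why: Proposed new method: the amide base should remove the only acidic C–H (C8–H, α to the lactone carbonyl), and the α-alkoxy enolate 15 should undergo a [1,2]-Wittig shift in which the O8–C7 bond breaks homolytically to a tethered pair (the ketyl of the α-ketolactone and the aryl- and oxygen-stabilised C7 radical) that recombines at C8, so that the six-membered dioxane loses O8 from the ring and becomes the tetrahydrofuran ring B while O8 ends as the tertiary alkoxide. The closest known reaction types are the acetal [1,2]-Wittig rearrangement (O-glycoside to C-glycoside, with retention at the migrating acetal carbon) and the [1,2]-Wittig shift of α-benzyloxy lactam and ester enolates; a ring-contracting version on a lactone enolate has not been shown. Ring B closes by 5-exo-trig recombination of the C7 radical with the ketyl carbon C8, the C8–O bond lying outside the new ring. The C8 stereocentre is controlled by the O–C9' tether, which can deliver C7 only to the lactone face that carries C9' and so gives the cis-fused bicycle with O8 cis to H8' (formal replacement of H8 by C7 with retention); the C7 stereocentre is controlled by the equatorial aryl of acetal 14, carried over with retention because cage recombination should be faster than rotation about O–C7, which places the aryl on the convex face. The step needs site-selective deprotonation (secured by the acidity gap between the lactone α-hydrogen and the benzylic acetal hydrogen and by the hindered base at −78 °C) and rearrangement in preference to fragmentation of the enolate (secured by the absence of a leaving group β to the enolate carbon and by the tether that holds the radical pair together).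

Step 11
Reactants: 16 cis-fused 8-hydroxy lactone
Product: 17 (7S,8S,7'R,8'S)-4,8-di-Ar-3,7-dioxabicyclo[3.3.0]octane-1,2-diol (lactol, both C9 anomers)
Conditions: i-Bu2AlH, CH2Cl2, −78 °C; aq. potassium sodium tartrate
Reagents that add atoms: none
Why: Partial reduction of the lactone to the lactol at low temperature, where the tetrahedral aluminate survives until work-up; one equivalent of hydride is used up by the tertiary hydroxyl.

Step 12
Reactants: 17 lactol
Product: 18 (7S,8R,7'R,8'S)-2,6-di-Ar-3,7-dioxabicyclo[3.3.0]octan-1-ol (bis-silyl ether of the 8-hydroxy furofuran)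
Conditions: Et3SiH, BF3·OEt2, CH2Cl2, −78 to −40 °C
Reagents that add atoms: none
Why: Ionic hydrogenation of the lactol, in which BF3 ionises the anomeric hydroxyl and the silane reduces the ring-A oxocarbenium ion to the C9 methylene, so the activating carbonyl is removed and no other stereocentre should be touched at low temperature.

Step 13
Reactants: 18 bis-silyl ether of the 8-hydroxy furofuran
Product: 19 (7S,8R,7'R,8'S)-2,6-di-Ar-3,7-dioxabicyclo[3.3.0]octan-1-yl acetate
Conditions: Ac2O, Et3N, DMAP, CH2Cl2, rt to 40 °C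
Reagents that add atoms: acetic anhydride, CC(=O)OC(C)=O
Why: DMAP-catalysed (Steglich-type) acylation of the tertiary alcohol, the only free hydroxyl since both phenols are silylated.

Step 14
Reactants: 19 silylated acetate
Product: 20 target (7S,8R,7'R,8'S)
Conditions: Bu4NF, AcOH, THF, 0 °C
Reagents that add atoms: none
Why: Fluoride cleavage of the two aryl silyl ethers, buffered with acetic acid so that the phenoxides should neither cleave nor take over the tertiary acetate.

**Compound list**

1 | vanillin (4-hydroxy-3-methoxybenzaldehyde) | COc1cc(C=O)ccc1O | starting material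
2 | 3-methoxy-4-(triisopropylsilyloxy)benzaldehyde (ArCHO) | COc1cc(C=O)ccc1O[Si](C(C)C)(C(C)C)C(C)C | intermediate
3 | [3-methoxy-4-(triisopropylsilyloxy)phenyl]methanol (ArCH2OH) | COc1cc(CO)ccc1O[Si](C(C)C)(C(C)C)C(C)C | intermediate
4 | 3-methoxy-4-(triisopropylsilyloxy)benzyl 2,2,2-trichloroacetimidate | COc1cc(COC(=N)C(Cl)(Cl)Cl)ccc1O[Si](C(C)C)(C(C)C)C(C)C | intermediate
5 | (R)-4-benzyloxazolidin-2-one | O=C1N[C@H](Cc2ccccc2)CO1 | starting material
6 | methyl 4-chloro-4-oxobutanoate | COC(=O)CCC(Cl)=O | starting material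
7 | methyl 4-[(R)-4-benzyl-2-oxooxazolidin-3-yl]-4-oxobutanoate | COC(=O)CCC(=O)N1[C@H](Cc2ccccc2)COC1=O | intermediate
8 | methyl (3R,4R)-3-{[(R)-4-benzyl-2-oxooxazolidin-3-yl]carbonyl}-4-hydroxy-4-Ar-butanoate (syn-aldol adduct) | COC(=O)C[C@H]([C@@H](O)c1ccc(O[Si](C(C)C)(C(C)C)C(C)C)c(OC)c1)C(=O)N1[C@H](Cc2ccccc2)COC1=O | intermediate
9 | (R)-4-benzyl-3-{[(2R,3R)-2-Ar-5-oxotetrahydrofuran-3-yl]carbonyl}oxazolidin-2-one (trans-lactone imide) | COc1cc([C@@H]2OC(=O)C[C@H]2C(=O)N3[C@H](Cc4ccccc4)COC3=O)ccc1O[Si](C(C)C)(C(C)C)C(C)C | intermediate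
10 | (4S,5R)-5-Ar-4-(hydroxymethyl)dihydrofuran-2(3H)-one (trans) | COc1cc([C@@H]2OC(=O)C[C@H]2CO)ccc1O[Si](C(C)C)(C(C)C)C(C)C | intermediate
11 | (4S,5R)-5-Ar-4-(ArCH2OCH2)dihydrofuran-2(3H)-one | COc1cc([C@@H]2OC(=O)C[C@H]2COCc3ccc(O[Si](C(C)C)(C(C)C)C(C)C)c(OC)c3)ccc1O[Si](C(C)C)(C(C)C)C(C)C | intermediate
12 | potassium enolate of 11 | COc1cc([C@@H]2OC([O-])=C[C@H]2COCc3ccc(O[Si](C(C)C)(C(C)C)C(C)C)c(OC)c3)ccc1O[Si](C(C)C)(C(C)C)C(C)C.[K+] | intermediate
13 | (3R,4R,5R)-5-Ar-3-hydroxy-4-(ArCH2OCH2)dihydrofuran-2(3H)-one (all-trans) | COc1cc([C@@H]2OC(=O)[C@H](O)[C@H]2COCc3ccc(O[Si](C(C)C)(C(C)C)C(C)C)c(OC)c3)ccc1O[Si](C(C)C)(C(C)C)C(C)C | intermediate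
14 | acetal lactone (7R,8R,7'R,8'S): 2-Ar-1,3-dioxane trans-fused at C8–C8' to the 5-Ar γ-lactone, all ring substituents equatorial | COc1cc([C@@H]2OC(=O)[C@@H]3O[C@H](c4ccc(O[Si](C(C)C)(C(C)C)C(C)C)c(OC)c4)OC[C@@H]23)ccc1O[Si](C(C)C)(C(C)C)C(C)C | intermediate
15 | potassium enolate of 14 (C8=C9–O−) | COc1cc([C@@H]2OC([O-])=C3O[C@H](c4ccc(O[Si](C(C)C)(C(C)C)C(C)C)c(OC)c4)OC[C@@H]23)ccc1O[Si](C(C)C)(C(C)C)C(C)C.[K+] | intermediate
16 | (7S,8S,7'R,8'S)-1-hydroxy-4,8-di-Ar-3,7-dioxabicyclo[3.3.0]octan-2-one (cis-fused 8-hydroxy lactone) | COc1cc([C@@H]2OC(=O)[C@@]3(O)[C@H](c4ccc(O[Si](C(C)C)(C(C)C)C(C)C)c(OC)c4)OC[C@@H]23)ccc1O[Si](C(C)C)(C(C)C)C(C)C | intermediate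
17 | (7S,8S,7'R,8'S)-4,8-di-Ar-3,7-dioxabicyclo[3.3.0]octane-1,2-diol (lactol, both C9 anomers) | COc1cc([C@@H]2OC(O)[C@@]3(O)[C@H](c4ccc(O[Si](C(C)C)(C(C)C)C(C)C)c(OC)c4)OC[C@@H]23)ccc1O[Si](C(C)C)(C(C)C)C(C)C | intermediate
18 | (7S,8R,7'R,8'S)-2,6-di-Ar-3,7-dioxabicyclo[3.3.0]octan-1-ol | COc1cc([C@@H]2OC[C@@]3(O)[C@H](c4ccc(O[Si](C(C)C)(C(C)C)C(C)C)c(OC)c4)OC[C@@H]23)ccc1O[Si](C(C)C)(C(C)C)C(C)C | intermediate
19 | (7S,8R,7'R,8'S)-2,6-di-Ar-3,7-dioxabicyclo[3.3.0]octan-1-yl acetate | COc1cc([C@@H]2OC[C@@]3(OC(C)=O)[C@H](c4ccc(O[Si](C(C)C)(C(C)C)C(C)C)c(OC)c4)OC[C@@H]23)ccc1O[Si](C(C)C)(C(C)C)C(C)C | intermediate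
20 | target (7S,8R,7'R,8'S) | COc1cc([C@@H]2OC[C@@]3(OC(C)=O)[C@H](c4ccc(O)c(OC)c4)OC[C@@H]23)ccc1O | target

**Step count and risks**

Total steps: 14.
Longest linear sequence: 11 steps (steps 1, 5, 6, 7, 8, 9, 10, 11, 12, 13, 14 from vanillin).

Three steps most likely to fail:

Step 10 (proposed new method). Homolysis of the O8–C7 bond in the stabilised enolate may be too slow below the temperature at which the enolate decomposes, or the radical pair may lose the C7 configuration before it recombines. The fallback uses a Norrish–Yang photocyclisation, an established way to close 3-hydroxytetrahydrofurans; it sets out from 13 and comes back at 18. The lactone of 13 would be reduced with i-Bu2AlH (CH2Cl2, −78 °C) to the lactol F1, which Et3SiH and BF3·OEt2 would take to the all-trans tetrahydrofuran-3-ol F2. Dess–Martin periodinane would then give the tetrahydrofuran-3-one F3. On irradiation (mercury lamp, Pyrex, benzene) the excited ketone should abstract a benzylic hydrogen of the ether through a seven-membered transition state, and the 1,5-biradical should close to the cis-fused tertiary alcohol 18. Steps 9 to 12 would then not be needed.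

Step 12. BF3·OEt2 may ionise the two electron-rich benzylic C–O bonds of the furofuran (C7–O and C7'–O) along with the lactol, which would lead to epimerisation at C7 or C7' or to reductive ring opening by the silane. The fallback avoids any carbocation; it sets out from 16 and comes back at 18. LiAlH4 (THF, 0 °C) would reduce the lactone to the triol F4. Selective sulfonylation of the primary hydroxyl of the 1,2-diol (TsCl, Et3N, cat. Bu2SnO, CH2Cl2) would give the primary tosylate F5. NaH in THF should then close ring A by attack of the C7' alkoxide on C9, directly or by way of the C8/C9 epoxide (5-exo-tet at the primary carbon in both cases), giving 18 with the C7'–O bond never broken.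

Step 9. The benzylic cation may be captured by traces of water, with loss of the benzyl group as the aldehyde, or the strained trans-fused ring may close under kinetic control to a mixture of acetal epimers. The fallback separates deprotection from acetal formation; it sets out from 13 and comes back at 14. DDQ in wet CH2Cl2 (pH 7 buffer) would cleave the ether on purpose to the diol F6, returning aldehyde 2. The diol F6 with 2 and PPTS (cat.) in benzene at reflux, with azeotropic removal of water, should then give 14 as the thermodynamic all-equatorial acetal.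

**Further compounds**

F1 | step 10 | (3R,4R,5R)-5-Ar-4-(ArCH2OCH2)tetrahydrofuran-2,3-diol (lactol, both anomers) | COc1cc([C@@H]2OC(O)[C@H](O)[C@H]2COCc3ccc(O[Si](C(C)C)(C(C)C)C(C)C)c(OC)c3)ccc1O[Si](C(C)C)(C(C)C)C(C)C
F2 | step 10 | (3R,4R,5R)-5-Ar-4-(ArCH2OCH2)tetrahydrofuran-3-ol (all-trans) | COc1cc([C@@H]2OC[C@H](O)[C@H]2COCc3ccc(O[Si](C(C)C)(C(C)C)C(C)C)c(OC)c3)ccc1O[Si](C(C)C)(C(C)C)C(C)C
F3 | step 10 | (4S,5R)-5-Ar-4-(ArCH2OCH2)dihydrofuran-3(2H)-one | COc1cc([C@@H]2OCC(=O)[C@H]2COCc3ccc(O[Si](C(C)C)(C(C)C)C(C)C)c(OC)c3)ccc1O[Si](C(C)C)(C(C)C)C(C)C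
F4 | step 12 | (7S,8R,7'R,8'S)-triol: 2-Ar-3-hydroxy-3-(hydroxymethyl)-4-[(R)-Ar(hydroxy)methyl]tetrahydrofuran | COc1cc([C@H](O)[C@@H]2CO[C@@H](c3ccc(O[Si](C(C)C)(C(C)C)C(C)C)c(OC)c3)[C@]2(O)CO)ccc1O[Si](C(C)C)(C(C)C)C(C)C
F5 | step 12 | primary 4-methylbenzenesulfonate of F4 (at C9) | COc1cc([C@H](O)[C@@H]2CO[C@@H](c3ccc(O[Si](C(C)C)(C(C)C)C(C)C)c(OC)c3)[C@]2(O)COS(=O)(=O)c4ccc(C)cc4)ccc1O[Si](C(C)C)(C(C)C)C(C)C
F6 | step 9 | (3R,4R,5R)-5-Ar-3-hydroxy-4-(hydroxymethyl)dihydrofuran-2(3H)-one (all-trans diol) | COc1cc([C@@H]2OC(=O)[C@H](O)[C@H]2CO)ccc1O[Si](C(C)C)(C(C)C)C(C)C
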